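**Plan**
1. Retrosynthesis: the lactone bond O1–C2 of half A is cut first (it closes last). Then the benzo ring and the lactone ring of half B are cut together at C4a'–C5' and O1'–C8a', back to a 4-alkynyl-4-hydroxycyclobutenone with a free C2' carboxylic acid. Further cuts: alkyne–squarate bond (C8a'–C8'), C3–C4 with O1–C2 (quinone methide annulation), C3–C3' (bromoacetate alkylation), C4'–alkyne (conjugate alkynylation).
2. Enabling feature (chroman-2-one numbering; unprimed = 5,7-dihydroxy half A, primed = 5,6,7,8-tetrahydroxy half B): C5', C6', C7' and C8' of ring B all bear oxygen and map onto the four carbons of a squaric ester. C4a' and C8a' map onto an alkyne held at C4', and O1' comes from the C2' carboxyl group.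
3. Forward order: C4' → C3' → lactone A by cis annulation (C3, C4) → lactone A opened and its phenol benzylated, so that the skeleton survives organolithium chemistry → acetylide addition to dibenzyl squarate → one thermal step closes both rings of half B → hydrogenolysis and acid relactonisation close ring A.
4. Stereochemistry: C4' from a chiral bisphosphine–rhodium catalyst, C3' from an (R)-benzyloxazolidinone, C3 and C4 from a chiral carbene catalyst (endo annulation, cis).
5. From step 11 on, C3 and C3' are alpha to carboxylates or see only neutral or acidic conditions.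

Key step: step 14

Assumption: the enantiomer of the bisphosphine (step 2) and of the triazolium salt (step 10) is the one whose sense of induction gives the drawn configuration; the antipode is used if the sense proves opposite.

**Route**

Step 1
Reactants: 1 4-(benzyloxy)benzaldehyde; 2 Meldrum's acid
Product: 3 5-[4-(benzyloxy)benzylidene]-2,2-dimethyl-1,3-dioxane-4,6-dione
Conditions: pyrrolidine (10 mol %), AcOH (10 mol %), PhMe, rt
Reagents that add atoms: none
Why: Knoevenagel condensation of the non-enolisable aldehyde with the strongly C–H acidic Meldrum's acid under amine–acid catalysis should give the doubly activated arylidene cleanly.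

Step 2
Reactants: 3 arylidene Meldrum's acid; 4 trimethylsilylacetylene
Product: 5 5-{(1R)-1-[4-(benzyloxy)phenyl]-3-(trimethylsilyl)prop-2-yn-1-yl}-2,2-dimethyl-1,3-dioxane-4,6-dione
Conditions: [Rh(OAc)(C2H4)2]2 (2.5 mol %), (S)-(6,6'-dimethoxybiphenyl-2,2'-diyl)bis[bis(3,5-dimethylphenyl)phosphine] (5.5 mol %), 1,4-dioxane, rt
Reagents that add atoms: none
Why: Rhodium-catalysed enantioselective conjugate alkynylation of arylidene Meldrum's acids with a silylacetylene is a known reaction, in which the alkynylrhodium species carrying the atropisomeric bisphosphine adds to one enantiotopic face of the alkene and so sets C4' (R), the silyl group suppressing alkyne dimerisation.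

Step 3
Reactants: 5 alkynylated Meldrum's acid
Product: 6 (3R)-3-[4-(benzyloxy)phenyl]-5-(trimethylsilyl)pent-4-ynoic acid
Conditions: DMF/H2O (10:1), 100 °C
Reagents that add atoms: water, O
Why: Hydrolysis of the 5-monosubstituted Meldrum's acid and decarboxylation of the resulting malonic acid occur on heating in wet DMF without base, so the silylalkyne and the non-enolisable C4' centre should be unaffected.

Step 4
Reactants: 6 pentynoic acid; 7 (R)-4-benzyloxazolidin-2-one
Product: 9 (4R)-4-benzyl-3-{(3R)-3-[4-(benzyloxy)phenyl]-5-(trimethylsilyl)pent-4-ynoyl}oxazolidin-2-one, via mixed pivalic anhydride 8 (not isolated)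
Conditions: t-BuCOCl, Et3N, THF, −20 °C; then 7, LiCl, rt
Reagents that add atoms: none
Why: N-Acylation of the oxazolidinone through the mixed pivalic anhydride (LiCl/Et3N variant) is the standard way to attach an Evans auxiliary and involves no enolisable stereocentre.

Step 5
Reactants: 9 acyl oxazolidinone; 10 tert-butyl bromoacetate
Product: 11 tert-butyl (3R,4R)-3-{[(4R)-4-benzyl-2-oxooxazolidin-3-yl]carbonyl}-4-[4-(benzyloxy)phenyl]-6-(trimethylsilyl)hex-5-ynoate
Conditions: NaN(SiMe3)2, THF, −78 °C; then 10, −78 → −40 °C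
Reagents that add atoms: none
Why: Evans asymmetric alkylation, in which the chelated Z-sodium enolate is alkylated by the reactive bromoacetate on the face opposite the benzyl group of the (R)-oxazolidinone, sets C3' (3R in this compound) independently of the existing C4' centre.

Step 6
Reactants: 11 tert-butyl ester
Product: 12 (3R,4R)-3-{[(4R)-4-benzyl-2-oxooxazolidin-3-yl]carbonyl}-4-[4-(benzyloxy)phenyl]-6-(trimethylsilyl)hex-5-ynoic acid
Conditions: TFA/CH2Cl2 (1:4), 0 °C → rt
Reagents that add atoms: none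
Why: Acidolysis of the tert-butyl ester by TFA (loss of isobutene) frees the C2 carboxyl group, while the imide, the aryl benzyl ether and the alkynylsilane are stable to brief exposure to this acid.

Step 7
Reactants: 13 2,4,6-trihydroxybenzaldehyde
Product: 14 2,4-bis(benzyloxy)-6-hydroxybenzaldehyde
Conditions: BnBr (2.1 equiv), K2CO3, DMF, 0 °C → rt
Reagents that add atoms: benzyl bromide, BrCc1ccccc1
Why: Williamson etherification should be selective because the hydroxyl group hydrogen-bonded to the aldehyde is the least nucleophilic, so the 4-OH and one of the two equivalent ortho OH groups are benzylated and the chelated one stays free.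

Step 8
Reactants: 14 salicylaldehyde; 15 4-(benzyloxy)phenylmagnesium bromide
Product: 16 3,5-bis(benzyloxy)-2-{[4-(benzyloxy)phenyl](hydroxy)methyl}phenol (racemic)
Conditions: 15 (2.3 equiv), THF, 0 °C → rt; aq. NH4Cl
Reagents that add atoms: none
Why: Grignard addition to the aldehyde, after deprotonation of the phenol by the first equivalent, gives the ortho-hydroxybenzhydrol, whose racemic carbinol centre is of no consequence because it becomes trigonal in the quinone methide.

Step 9
Reactants: 16 ortho-hydroxybenzhydrol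
Product: 17 3,5-bis(benzyloxy)-2-{[4-(benzyloxy)phenyl](4-methylphenylsulfonyl)methyl}phenol (racemic)
Conditions: p-TolSO2H, CH2Cl2, rt
Reagents that add atoms: p-toluenesulfinic acid, Cc1ccc(cc1)S(=O)O
Why: The doubly donor-stabilised benzhydryl cation forms under the mild acidity of the sulfinic acid and is captured at sulfur, a standard substitution that gives a bench-stable sulfone from which base regenerates the ortho-quinone methide.

Step 10
Reactants: 12 hexynoic acid; 17 sulfone
Product: 20 (4R)-4-benzyl-3-{(2S,3R)-2-[(3S,4R)-5,7-bis(benzyloxy)-4-(4-benzyloxyphenyl)-2-oxochroman-3-yl]-3-(4-benzyloxyphenyl)-5-(trimethylsilyl)pent-4-ynoyl}oxazolidin-2-one, via acyl imidazole 18 (not isolated), via ortho-quinone methide 19 (not isolated)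
Conditions: 1,1'-carbonyldiimidazole, THF, rt; then 17, (5aS,10bR)-2-mesityl-5a,10b-dihydro-4H,6H-indeno[2,1-b][1,2,4]triazolo[4,3-d][1,4]oxazin-2-ium chloride (15 mol %), K2CO3, 4 Å MS, THF, 0 °C → rt
Reagents that add atoms: none
Why: Carbene-catalysed formal [4+2] annulation (Michael addition then lactonisation) of an azolium enolate with an ortho-quinone methide is a known route to cis-3,4-disubstituted 4-aryl dihydrocoumarins, in which the Z-enolate adds in an endo arrangement so that H3 and H4 end cis and the chiral triazolylidene selects the enolate face, setting C3 (S) and C4 (R).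

Step 11
Reactants: 20 lactone imide
Product: 22 (2S,3S)-2-{(R)-[4-(benzyloxy)phenyl][2,4,6-tris(benzyloxy)phenyl]methyl}-3-{(1S)-1-[4-(benzyloxy)phenyl]prop-2-yn-1-yl}butanedioic acid, via trilithium phenoxide dicarboxylate 21 (not isolated)
Conditions: LiOH, H2O2, THF/H2O (3:1), 0 °C → rt; Na2SO3; then BnBr, n-Bu4NI (cat.), 40 °C; 1 M HCl to pH 2
Reagents that add atoms: lithium hydroxide, [Li+].[OH-]; hydrogen peroxide, OO; benzyl bromide, BrCc1ccccc1
Why: Lithium hydroperoxide cleaves the imide at the exocyclic carbonyl and opens the aryl lactone, hydroxide removes the alkynylsilane, and the freed phenoxide is then benzylated in the aqueous medium (Williamson etherification), where carboxylates are poor nucleophiles and any benzyl ester is saponified again, while C3 and C3' are safe because they sit alpha to carboxylates.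

Step 12
Reactants: 23 squaric acid
Product: 24 3,4-bis(benzyloxy)cyclobut-3-ene-1,2-dione
Conditions: BnOH, PhMe, reflux, Dean–Stark trap
Reagents that add atoms: benzyl alcohol, OCc1ccccc1
Why: Squaric acid is a vinylogous carboxylic acid and is esterified by benzyl alcohol with azeotropic removal of water (Fischer-type esterification).

Step 13
Reactants: 22 alkynyl diacid; 24 dibenzyl squarate
Product: 25 (2S,3S)-2-{(R)-[4-(benzyloxy)phenyl][2,4,6-tris(benzyloxy)phenyl]methyl}-3-{(1R)-1-[4-(benzyloxy)phenyl]-3-[2,3-bis(benzyloxy)-1-hydroxy-4-oxocyclobut-2-en-1-yl]prop-2-yn-1-yl}butanedioic acid (both carbinol epimers)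
Conditions: n-BuLi (3.05 equiv), THF, −78 °C; cannulate into 24, THF, −78 °C; aq. NH4Cl, then cold dilute HCl to pH 3; use without storage
Reagents that add atoms: none
Why: 1,2-Addition of a lithium acetylide to one carbonyl group of a squaric ester is the standard entry to 4-alkynyl-4-hydroxycyclobutenones, the two lithium carboxylates are inert and shield C3 and C3' from deprotonation, n-BuLi is used so that no amine is present to attack the squarate, and the new carbinol centre (formed unselectively) is destroyed in the next step.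

Step 14
Reactants: 25 4-alkynyl-4-hydroxycyclobutenone diacid
Product: 28 (2S,3R)-2-[(3S,4R)-6,7-bis(benzyloxy)-4-(4-benzyloxyphenyl)-5,8-dihydroxy-2-oxochroman-3-yl]-3-(4-benzyloxyphenyl)-3-[2,4,6-tris(benzyloxy)phenyl]propanoic acid, via vinylketene 26 (not isolated), via quinone diacid 27 (not isolated)
Conditions: degassed PhMe, 110 °C, argon; then camphorsulfonic acid (5 mol %), 60 °C, same flask
Reagents that add atoms: none
Why: Proposed new method: conrotatory 4π ring opening of cyclobutenone 25 (hydroxyl group rotating outward) should give the alkynyl vinylketene 26, whose ketene carbon bonds to the distal alkyne carbon (C5'–C4a', 6-endo-dig closure of the benzo ring through a transient diradical), and hydrogen transfer from the hydroxyl group gives quinone 27 with C4' on C4a' and hydrogen on C8a'. The C2' carboxylic acid then adds to C8a', which is beta to the C5' carbonyl, in a 6-endo-trig conjugate addition that closes the lactone ring (O1'–C8a'), and enolisation gives the hydroquinone, so ring B arrives at the oxidation level of the target without oxidant or reductant. The closest known reaction types are the Moore rearrangement of 4-alkynyl-4-hydroxycyclobutenones to benzoquinones and the acid-catalysed Thiele–Winter addition of carboxylic acid derivatives to quinones; their union in one flask is not established. No stereocentre is formed, and both carbinol epimers of 25 converge. The step needs six- rather than five-membered ketene closure, which the secondary alkyl (not radical-stabilising) substituent on the alkyne terminus favours, and it needs attack at C8a' by the C2' rather than the C2 carboxyl group, which follows because C8a' is the only unsubstituted quinone carbon and only the C2' acid reaches it through a six-membered ring. Acid is added only after the rearrangement because the hydroxycyclobutenone is acid-labile, and no base is used so that C3' of the new aryl lactone and C4' next to the quinone are not epimerised.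

Step 15
Reactants: 28 heptabenzyl lactone acid
Product: 30 (3S,4R,3'S,4'R)-5,5',6',7,7',8'-hexahydroxy-4,4'-bis(4-hydroxyphenyl)-[3,3'-bichromane]-2,2'-dione (target CNP0064734.1), via nonahydroxy acid 29 (not isolated)
Conditions: H2 (1 atm), 10% Pd/C, EtOAc/AcOH (9:1), rt, air excluded; filter under argon; degassed AcOH, 50 °C; evaporate
Reagents that add atoms: none
Why: Hydrogenolysis cleaves the seven benzyl ethers under neutral conditions without touching the aryl lactone, and the freed hydroxy acid 29 should close lactone A by acid-catalysed lactonisation of a 3-(2-hydroxyaryl)propanoic acid (either ortho hydroxyl group of the symmetric ring gives the same lactone), with no base present to epimerise C3 or C3'.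

**Compound list**

1 | 4-(benzyloxy)benzaldehyde | O=Cc1ccc(OCc2ccccc2)cc1 | starting material
2 | Meldrum's acid (2,2-dimethyl-1,3-dioxane-4,6-dione) | CC1(C)OC(=O)CC(=O)O1 | starting material
3 | 5-[4-(benzyloxy)benzylidene]-2,2-dimethyl-1,3-dioxane-4,6-dione | CC1(C)OC(=O)C(=Cc2ccc(OCc3ccccc3)cc2)C(=O)O1 | intermediate
4 | trimethylsilylacetylene | C#C[Si](C)(C)C | starting material
5 | 5-{(1R)-1-[4-(benzyloxy)phenyl]-3-(trimethylsilyl)prop-2-yn-1-yl}-2,2-dimethyl-1,3-dioxane-4,6-dione | CC1(C)OC(=O)C(C(=O)O1)[C@H](c1ccc(OCc2ccccc2)cc1)C#C[Si](C)(C)C | intermediate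
6 | (3R)-3-[4-(benzyloxy)phenyl]-5-(trimethylsilyl)pent-4-ynoic acid | OC(=O)C[C@H](c1ccc(OCc2ccccc2)cc1)C#C[Si](C)(C)C | intermediate
7 | (R)-4-benzyloxazolidin-2-one | O=C1N[C@H](Cc2ccccc2)CO1 | starting material
8 | (3R)-3-[4-(benzyloxy)phenyl]-5-(trimethylsilyl)pent-4-ynoic pivalic anhydride (not isolated) | CC(C)(C)C(=O)OC(=O)C[C@H](c1ccc(OCc2ccccc2)cc1)C#C[Si](C)(C)C | intermediate
9 | (4R)-4-benzyl-3-{(3R)-3-[4-(benzyloxy)phenyl]-5-(trimethylsilyl)pent-4-ynoyl}oxazolidin-2-one | O=C(C[C@H](c1ccc(OCc2ccccc2)cc1)C#C[Si](C)(C)C)N1[C@H](Cc2ccccc2)COC1=O | intermediate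
10 | tert-butyl bromoacetate | CC(C)(C)OC(=O)CBr | starting material
11 | tert-butyl (3R,4R)-3-{[(4R)-4-benzyl-2-oxooxazolidin-3-yl]carbonyl}-4-[4-(benzyloxy)phenyl]-6-(trimethylsilyl)hex-5-ynoate | CC(C)(C)OC(=O)C[C@@H](C(=O)N1[C@H](Cc2ccccc2)COC1=O)[C@H](c1ccc(OCc2ccccc2)cc1)C#C[Si](C)(C)C | intermediate
12 | (3R,4R)-3-{[(4R)-4-benzyl-2-oxooxazolidin-3-yl]carbonyl}-4-[4-(benzyloxy)phenyl]-6-(trimethylsilyl)hex-5-ynoic acid | OC(=O)C[C@@H](C(=O)N1[C@H](Cc2ccccc2)COC1=O)[C@H](c1ccc(OCc2ccccc2)cc1)C#C[Si](C)(C)C | intermediate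
13 | 2,4,6-trihydroxybenzaldehyde | O=Cc1c(O)cc(O)cc1O | starting material
14 | 2,4-bis(benzyloxy)-6-hydroxybenzaldehyde | O=Cc1c(O)cc(OCc2ccccc2)cc1OCc1ccccc1 | intermediate
15 | 4-(benzyloxy)phenylmagnesium bromide | Br[Mg]c1ccc(OCc2ccccc2)cc1 | starting material
16 | 3,5-bis(benzyloxy)-2-{[4-(benzyloxy)phenyl](hydroxy)methyl}phenol (racemic) | OC(c1ccc(OCc2ccccc2)cc1)c1c(O)cc(OCc2ccccc2)cc1OCc1ccccc1 | intermediate
17 | 3,5-bis(benzyloxy)-2-{[4-(benzyloxy)phenyl](4-methylphenylsulfonyl)methyl}phenol (racemic) | Cc1ccc(cc1)S(=O)(=O)C(c1ccc(OCc2ccccc2)cc1)c1c(O)cc(OCc2ccccc2)cc1OCc1ccccc1 | intermediate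
18 | 1-acylimidazole of acid 12 (3R,4R; acyl group on N1 of imidazole; not isolated) | O=C(C[C@@H](C(=O)N1[C@H](Cc2ccccc2)COC1=O)[C@H](c1ccc(OCc2ccccc2)cc1)C#C[Si](C)(C)C)n1ccnc1 | intermediate
19 | 6-[4-(benzyloxy)benzylidene]-3,5-bis(benzyloxy)cyclohexa-2,4-dien-1-one (ortho-quinone methide, alkene geometry not fixed; not isolated) | O=C1C=C(OCc2ccccc2)C=C(OCc2ccccc2)C1=Cc1ccc(OCc2ccccc2)cc1 | intermediate
20 | (4R)-4-benzyl-3-{(2S,3R)-2-[(3S,4R)-5,7-bis(benzyloxy)-4-(4-benzyloxyphenyl)-2-oxochroman-3-yl]-3-(4-benzyloxyphenyl)-5-(trimethylsilyl)pent-4-ynoyl}oxazolidin-2-one (H3 and H4 cis) | O=C1Oc2cc(OCc3ccccc3)cc(OCc3ccccc3)c2[C@@H](c2ccc(OCc3ccccc3)cc2)[C@H]1[C@@H](C(=O)N1[C@H](Cc2ccccc2)COC1=O)[C@H](c1ccc(OCc2ccccc2)cc1)C#C[Si](C)(C)C | intermediate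
21 | trilithium (2S,3S)-2-{(R)-[2,4-bis(benzyloxy)-6-oxidophenyl][4-(benzyloxy)phenyl]methyl}-3-{(1S)-1-[4-(benzyloxy)phenyl]prop-2-yn-1-yl}butanedioate (not isolated) | [Li+].[Li+].[Li+].[O-]C(=O)[C@@H]([C@H](c1ccc(OCc2ccccc2)cc1)c1c([O-])cc(OCc2ccccc2)cc1OCc1ccccc1)[C@@H](C([O-])=O)[C@H](c1ccc(OCc2ccccc2)cc1)C#C | intermediate
22 | (2S,3S)-2-{(R)-[4-(benzyloxy)phenyl][2,4,6-tris(benzyloxy)phenyl]methyl}-3-{(1S)-1-[4-(benzyloxy)phenyl]prop-2-yn-1-yl}butanedioic acid | OC(=O)[C@@H]([C@H](c1ccc(OCc2ccccc2)cc1)c1c(OCc2ccccc2)cc(OCc2ccccc2)cc1OCc1ccccc1)[C@@H](C(=O)O)[C@H](c1ccc(OCc2ccccc2)cc1)C#C | intermediate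
23 | squaric acid | OC1=C(O)C(=O)C1=O | starting material
24 | 3,4-bis(benzyloxy)cyclobut-3-ene-1,2-dione (dibenzyl squarate) | O=C1C(=O)C(OCc2ccccc2)=C1OCc1ccccc1 | intermediate
25 | (2S,3S)-2-{(R)-[4-(benzyloxy)phenyl][2,4,6-tris(benzyloxy)phenyl]methyl}-3-{(1R)-1-[4-(benzyloxy)phenyl]-3-[2,3-bis(benzyloxy)-1-hydroxy-4-oxocyclobut-2-en-1-yl]prop-2-yn-1-yl}butanedioic acid (both epimers at the carbinol carbon) | OC(=O)[C@@H]([C@H](c1ccc(OCc2ccccc2)cc1)c1c(OCc2ccccc2)cc(OCc2ccccc2)cc1OCc1ccccc1)[C@@H](C(=O)O)[C@H](c1ccc(OCc2ccccc2)cc1)C#CC1(O)C(=O)C(OCc2ccccc2)=C1OCc1ccccc1 | intermediate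
26 | (2S,3S)-2-{(R)-[4-(benzyloxy)phenyl][2,4,6-tris(benzyloxy)phenyl]methyl}-3-{(1R,4Z)-5,6-bis(benzyloxy)-1-[4-(benzyloxy)phenyl]-4-hydroxy-7-oxohepta-4,6-dien-2-yn-1-yl}butanedioic acid (vinylketene; not isolated) | OC(=O)[C@@H]([C@H](c1ccc(OCc2ccccc2)cc1)c1c(OCc2ccccc2)cc(OCc2ccccc2)cc1OCc1ccccc1)[C@@H](C(=O)O)[C@H](c1ccc(OCc2ccccc2)cc1)C#C/C(O)=C(OCc1ccccc1)\C(OCc1ccccc1)=C=O | intermediate
27 | (2S,3S)-2-{(R)-[4-(benzyloxy)phenyl][2,4,6-tris(benzyloxy)phenyl]methyl}-3-{(R)-[4,5-bis(benzyloxy)-3,6-dioxocyclohexa-1,4-dien-1-yl][4-(benzyloxy)phenyl]methyl}butanedioic acid (quinone; not isolated) | OC(=O)[C@@H]([C@H](c1ccc(OCc2ccccc2)cc1)c1c(OCc2ccccc2)cc(OCc2ccccc2)cc1OCc1ccccc1)[C@@H](C(=O)O)[C@H](c1ccc(OCc2ccccc2)cc1)C1=CC(=O)C(OCc2ccccc2)=C(OCc2ccccc2)C1=O | intermediate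
28 | (2S,3R)-2-[(3S,4R)-6,7-bis(benzyloxy)-4-(4-benzyloxyphenyl)-5,8-dihydroxy-2-oxochroman-3-yl]-3-(4-benzyloxyphenyl)-3-[2,4,6-tris(benzyloxy)phenyl]propanoic acid | OC(=O)[C@@H]([C@H](c1ccc(OCc2ccccc2)cc1)c1c(OCc2ccccc2)cc(OCc2ccccc2)cc1OCc1ccccc1)[C@H]1C(=O)Oc2c(O)c(OCc3ccccc3)c(OCc3ccccc3)c(O)c2[C@H]1c1ccc(OCc2ccccc2)cc1 | intermediate
29 | (2S,3R)-3-(4-hydroxyphenyl)-2-[(3S,4R)-5,6,7,8-tetrahydroxy-4-(4-hydroxyphenyl)-2-oxochroman-3-yl]-3-(2,4,6-trihydroxyphenyl)propanoic acid (not isolated) | OC(=O)[C@@H]([C@H](c1ccc(O)cc1)c1c(O)cc(O)cc1O)[C@H]1C(=O)Oc2c(O)c(O)c(O)c(O)c2[C@H]1c1ccc(O)cc1 | intermediate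
30 | (3S,4R,3'S,4'R)-5,5',6',7,7',8'-hexahydroxy-4,4'-bis(4-hydroxyphenyl)-[3,3'-bichromane]-2,2'-dione (CNP0064734.1; aryl and C3 substituent cis in both rings) | O=C1Oc2cc(O)cc(O)c2[C@@H](c2ccc(O)cc2)[C@H]1[C@H]1C(=O)Oc2c(O)c(O)c(O)c(O)c2[C@H]1c1ccc(O)cc1 | target

**Step count**

Total: 15 steps. Longest linear sequence: 11 steps (steps 1–6, 10, 11, 13, 14, 15).

**Steps most likely to fail**

Step 14 (proposed new method). The alkyl quinone may tautomerise to a quinone methide at C4' before the carboxyl group adds, which would erode the C4' configuration or let the C2 acid capture it as a five-membered lactone. The ketene may also close in the five-membered sense, or the conjugate addition may stall at the quinone. Fallback, known reactions only: cyclobutenone 25 is heated in toluene without acid and quinone diacid 27 is isolated (Moore rearrangement). Thiele–Winter acetoxylation (Ac2O, cat. H2SO4, 0 °C) then places an acetoxy group on C8a', acetylates both hydroquinone oxygens and dehydrates the succinic acid, giving triacetoxyarene anhydride F1. Degassed aqueous LiOH in THF at 0 °C, then acidification, removes the three acetates and opens the anhydride to trihydroxy diacid F2, in which no stereocentre is alpha to an ester. Acid-catalysed lactonisation (TsOH cat., toluene, 60 °C) closes the C2' acid onto O8a' to give 28, or onto the equivalent oxygen at C5' to give lactone regioisomer F3. After debenzylation ring B carries only hydroxyl groups and is symmetric about the C4a'–C7' axis, so 28 and F3 both lead to 30 in step 15. The route is rejoined at 28.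

Step 10. The hindered acyl azolium may enolise and add slowly, the existing C3' and C4' centres may oppose the catalyst (mismatch), or C3 may epimerise from cis to trans under carbonate. Fallback: acid 12 is esterified with the phenol of aldehyde 14 (EDC, DMAP cat., CH2Cl2) to aryl ester F4, which is closed by intramolecular Knoevenagel-type condensation (piperidinium acetate, toluene, 60 °C) to 3-substituted coumarin F5. Conjugate addition of the aryl cuprate made from Grignard reagent 15 and CuBr·SMe2 (Me3SiCl, THF, −78 °C) is directed by the C3' centre, and the lactone enolate is then protonated at −78 °C on the face away from the new C4 aryl group (cis product by kinetic protonation). This rejoins the route at 20.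

Step 13. The trilithium salt may aggregate or precipitate, deprotonation at the benzylic–propargylic C4'–H may compete (propargyl–allene isomerisation), or addition to the squarate may be incomplete. Fallback: diacid 22 is converted into diallyl ester F6 (allyl bromide, KHCO3, DMF). The alkyne alone is deprotonated with LiN(SiMe3)2 (1.05 equiv, THF, −78 °C; both ester alpha hydrogens are tertiary and flanked by branched carbons) and added to 24 to give cyclobutenol diallyl ester F7. The allyl groups are removed under neutral conditions with the zerovalent palladium complex Pd(PPh3)4 and PhSiH3 (CH2Cl2, rt), which rejoins the route at 25.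

**Further compounds**

F1 | step 14 | (3S,4S)-3-{(R)-[4-(benzyloxy)phenyl][2,4,6-tris(benzyloxy)phenyl]methyl}-4-{(R)-[4-(benzyloxy)phenyl][2,3,6-triacetoxy-4,5-bis(benzyloxy)phenyl]methyl}oxolane-2,5-dione (trans anhydride) | O=C1OC(=O)[C@@H]([C@H](c2ccc(OCc3ccccc3)cc2)c2c(OC(C)=O)c(OC(C)=O)c(OCc3ccccc3)c(OCc3ccccc3)c2OC(C)=O)[C@@H]1[C@H](c1ccc(OCc2ccccc2)cc1)c1c(OCc2ccccc2)cc(OCc2ccccc2)cc1OCc1ccccc1
F2 | step 14 | (2S,3S)-2-{(R)-[4-(benzyloxy)phenyl][2,4,6-tris(benzyloxy)phenyl]methyl}-3-{(R)-[4-(benzyloxy)phenyl][4,5-bis(benzyloxy)-2,3,6-trihydroxyphenyl]methyl}butanedioic acid | OC(=O)[C@@H]([C@H](c1ccc(OCc2ccccc2)cc1)c1c(OCc2ccccc2)cc(OCc2ccccc2)cc1OCc1ccccc1)[C@@H](C(=O)O)[C@H](c1ccc(OCc2ccccc2)cc1)c1c(O)c(O)c(OCc2ccccc2)c(OCc2ccccc2)c1O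
F3 | step 14 | (2S,3R)-2-[(3S,4R)-7,8-bis(benzyloxy)-4-(4-benzyloxyphenyl)-5,6-dihydroxy-2-oxochroman-3-yl]-3-(4-benzyloxyphenyl)-3-[2,4,6-tris(benzyloxy)phenyl]propanoic acid | OC(=O)[C@@H]([C@H](c1ccc(OCc2ccccc2)cc1)c1c(OCc2ccccc2)cc(OCc2ccccc2)cc1OCc1ccccc1)[C@H]1C(=O)Oc2c(OCc3ccccc3)c(OCc3ccccc3)c(O)c(O)c2[C@H]1c1ccc(OCc2ccccc2)cc1
F4 | step 10 | 3,5-bis(benzyloxy)-2-formylphenyl (3R,4R)-3-{[(4R)-4-benzyl-2-oxooxazolidin-3-yl]carbonyl}-4-[4-(benzyloxy)phenyl]-6-(trimethylsilyl)hex-5-ynoate | O=Cc1c(OC(=O)C[C@@H](C(=O)N2[C@H](Cc3ccccc3)COC2=O)[C@H](c2ccc(OCc3ccccc3)cc2)C#C[Si](C)(C)C)cc(OCc2ccccc2)cc1OCc1ccccc1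
F5 | step 10 | (4R)-4-benzyl-3-{(2S,3R)-2-[5,7-bis(benzyloxy)-2-oxo-2H-chromen-3-yl]-3-(4-benzyloxyphenyl)-5-(trimethylsilyl)pent-4-ynoyl}oxazolidin-2-one | O=C1Oc2cc(OCc3ccccc3)cc(OCc3ccccc3)c2C=C1[C@@H](C(=O)N1[C@H](Cc2ccccc2)COC1=O)[C@H](c1ccc(OCc2ccccc2)cc1)C#C[Si](C)(C)C
F6 | step 13 | diallyl (2S,3S)-2-{(R)-[4-(benzyloxy)phenyl][2,4,6-tris(benzyloxy)phenyl]methyl}-3-{(1S)-1-[4-(benzyloxy)phenyl]prop-2-yn-1-yl}butanedioate | C=CCOC(=O)[C@@H]([C@H](c1ccc(OCc2ccccc2)cc1)c1c(OCc2ccccc2)cc(OCc2ccccc2)cc1OCc1ccccc1)[C@@H](C(=O)OCC=C)[C@H](c1ccc(OCc2ccccc2)cc1)C#C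
F7 | step 13 | diallyl ester of 25 (both carbinol epimers) | C=CCOC(=O)[C@@H]([C@H](c1ccc(OCc2ccccc2)cc1)c1c(OCc2ccccc2)cc(OCc2ccccc2)cc1OCc1ccccc1)[C@@H](C(=O)OCC=C)[C@H](c1ccc(OCc2ccccc2)cc1)C#CC1(O)C(=O)C(OCc2ccccc2)=C1OCc1ccccc1
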